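**Plan**
- Retrosynthesis cuts ring C at O1–C2 and C2–C3 (C2 goes back to DMF), then the C6–OH bond, then the O–CH3 bond at C7, and last the C4–C4a acyl bond, leaving resorcinol and 3,4,5-trimethoxyphenylacetic acid.
- Forward: C-acylation joins ring A to the C4–C3–ring B chain, the non-chelated hydroxyl is methylated, the C6 oxygen is introduced, and the pyranone ring C is closed last.
- Enabling feature: the only free hydroxyl, on C6 of ring A, is para to C8a, the carbon bearing O1. While ring C is open, O1 is a free phenol, and peroxodisulfate hydroxylates the carbon para to a phenol.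
- The hydroxyl that must stay free is introduced after the methylation, so the route needs no protecting group.
- The target has no stereocentre and no stereogenic double bond, so no stereocontrol is needed.

Key step: step 3

Remark: the target is read as 6-hydroxy-7-methoxy-3-(3,4,5-trimethoxyphenyl)-4H-chromen-4-one (ring A benzo, ring B trimethoxyphenyl, ring C pyranone).
Remark: BF3·Et2O is the solvent in step 1 and a Lewis-acid promoter in step 4 and enters neither balanced equation; intermediate 7 is written as the monopotassium salt present after acidification.

**Step 1**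
Reactants: 1 resorcinol; 2 (3,4,5-trimethoxyphenyl)acetic acid
Product: 3 deoxybenzoin 1-(2,4-dihydroxyphenyl)-2-(3,4,5-trimethoxyphenyl)ethanone
Conditions: BF3·Et2O (solvent), 85 °C, N2; aq NaOAc work-up
Reagents that add atoms: none
Why: Friedel–Crafts C-acylation of a phenol by a carboxylic acid in BF3·Et2O (Nencki-type, through the aryl ester and a Fries shift) should go to C4 of resorcinol, ortho to one hydroxyl and para to the other, and stop at the mono-ketone because the chelated o-hydroxy ketone is deactivated, while resorcinol is far more nucleophilic than the trimethoxyphenyl ring of 2.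

**Step 2**
Reactants: 3 deoxybenzoin 1-(2,4-dihydroxyphenyl)-2-(3,4,5-trimethoxyphenyl)ethanone; 4 dimethyl sulfate
Product: 5 monomethyl ether 1-(2-hydroxy-4-methoxyphenyl)-2-(3,4,5-trimethoxyphenyl)ethanone
Conditions: Me2SO4 (1.05 equiv), K2CO3 (1.1 equiv), acetone, reflux
Reagents that add atoms: dimethyl sulfate (4), COS(=O)(=O)OC
Why: Williamson O-methylation under weak base should touch only the C4 hydroxyl, which is free and the more acidic (para to the carbonyl), because the C2 hydroxyl is held in a hydrogen bond to the ketone, as in the conversion of 2,4-dihydroxyacetophenone into its 4-methyl ether.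

**Step 3**
Reactants: 5 monomethyl ether 1-(2-hydroxy-4-methoxyphenyl)-2-(3,4,5-trimethoxyphenyl)ethanone; 6 potassium peroxodisulfate
Product: 8 hydroquinone ketone 1-(2,5-dihydroxy-4-methoxyphenyl)-2-(3,4,5-trimethoxyphenyl)ethanone, via potassium aryl sulfate 7 (not isolated)
Conditions: K2S2O8 (1.1 equiv, aq, added over 4 h), aq KOH, pyridine, 15–20 °C, 24 h; HCl to pH 4, EtOAc wash (returns 5); aqueous layer, HCl, Na2SO3, 90 °C, N2
Reagents that add atoms: potassium peroxodisulfate (6), [K+].[K+].[O-]S(=O)(=O)OOS(=O)(=O)[O-]
Why: In aqueous KOH the phenoxide of 5, an ambident nucleophile, should attack a peroxide oxygen of S2O8(2−) through the ring carbon para to O− (C5 of the ketone ring, the future C6), displacing sulfate; the cyclohexadienone tautomerises to aryl sulfate 7, which resists further persulfate, and hot acid then cleaves its S–O bond to release hydroquinone 8. This is the Elbs peroxodisulfate oxidation, established for 2-hydroxyaryl ketones such as 2-hydroxy-4-methoxyacetophenone. The step forms one C–O bond, closes no ring and creates no stereocentre. Para attack is inherent to the mechanism and is favoured here because C5 is unsubstituted, ortho to the methoxyl and meta to the acyl group, whereas the ortho carbon C3 is crowded between OH and OMe. The phenoxide, the dominant anion at this pH, should outrun the small share of benzylic enolate, and slow addition at 15–20 °C with pyridine as co-solvent should hold back radical oxidation of the methylene. Conversion is expected to be partial, so unchanged 5 is washed out at pH 4 and recycled while 7 stays in the water layer; sulfite and nitrogen protect the hydroquinone during hydrolysis.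

**Step 4**
Reactants: 8 hydroquinone ketone 1-(2,5-dihydroxy-4-methoxyphenyl)-2-(3,4,5-trimethoxyphenyl)ethanone; 9 N,N-dimethylformamide
Product: 11 isoflavone 6-hydroxy-7-methoxy-3-(3,4,5-trimethoxyphenyl)-4H-chromen-4-one (target), via dimethylaminomethylene ketone 10 (not isolated)
Conditions: DMF, BF3·Et2O (4 equiv), then MeSO2Cl (3 equiv), 50 → 80 °C, N2; aq NaOAc work-up
Reagents that add atoms: N,N-dimethylformamide (9), CN(C)C=O
Why: The iminium salt formed from DMF and MeSO2Cl should C-formylate the benzylic methylene of the BF3-activated ketone (Vilsmeier-type aminomethylenation) to give enaminone 10, whose chelated 2-hydroxyl adds to the enamine carbon in a 6-endo-trig oxa-Michael step and expels dimethylamine to aromatise the pyranone; this one-pot deoxybenzoin-to-isoflavone closure is established for substrates with free phenolic hydroxyls, and any O-formate formed at the C5 hydroxyl is cleaved in the aqueous work-up.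

**Compound list**
1 | resorcinol (benzene-1,3-diol) | Oc1cccc(O)c1 | starting material
2 | (3,4,5-trimethoxyphenyl)acetic acid | COc1cc(CC(O)=O)cc(OC)c1OC | starting material
3 | 1-(2,4-dihydroxyphenyl)-2-(3,4,5-trimethoxyphenyl)ethanone | COc1cc(CC(=O)c2ccc(O)cc2O)cc(OC)c1OC | intermediate
4 | dimethyl sulfate | COS(=O)(=O)OC | starting material
5 | 1-(2-hydroxy-4-methoxyphenyl)-2-(3,4,5-trimethoxyphenyl)ethanone | COc1ccc(C(=O)Cc2cc(OC)c(OC)c(OC)c2)c(O)c1 | intermediate
6 | potassium peroxodisulfate | [K+].[K+].[O-]S(=O)(=O)OOS(=O)(=O)[O-] | starting material
7 | potassium 4-hydroxy-2-methoxy-5-[(3,4,5-trimethoxyphenyl)acetyl]phenyl sulfate (formed in the flask, not isolated) | COc1cc(O)c(C(=O)Cc2cc(OC)c(OC)c(OC)c2)cc1OS(=O)(=O)[O-].[K+] | intermediate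
8 | 1-(2,5-dihydroxy-4-methoxyphenyl)-2-(3,4,5-trimethoxyphenyl)ethanone | COc1cc(O)c(C(=O)Cc2cc(OC)c(OC)c(OC)c2)cc1O | intermediate
9 | N,N-dimethylformamide | CN(C)C=O | starting material
10 | 3-(dimethylamino)-1-(2,5-dihydroxy-4-methoxyphenyl)-2-(3,4,5-trimethoxyphenyl)prop-2-en-1-one (formed in the flask, not isolated; alkene geometry not fixed, either isomer cyclises) | COc1cc(O)c(C(=O)C(=CN(C)C)c2cc(OC)c(OC)c(OC)c2)cc1O | intermediate
11 | 6-hydroxy-7-methoxy-3-(3,4,5-trimethoxyphenyl)-4H-chromen-4-one | COc1cc2occ(-c3cc(OC)c(OC)c(OC)c3)c(=O)c2cc1O | target

**Step count**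
Total steps: 4. Longest linear sequence: 4 steps (1 → 3 → 5 → 8 → 11).

**Steps most likely to fail**

1. Step 3. The hydroxylation may stall at low conversion, and one-electron pathways may compete, causing oxidative coupling of the phenoxide and oxidation at the benzylic methylene; the hydroquinone may also be air-oxidised during hydrolysis. Fallback: the C6 oxygen would be brought in with the arene instead of by oxidation. The detour sets out from acid 2, which is condensed in BF3·Et2O at 85 °C with purchased 2-methoxybenzene-1,4-diol (methoxyhydroquinone, COc1cc(O)ccc1O). Friedel–Crafts acylation should take place at the carbon para to the methoxyl and ortho to a hydroxyl, and the route is rejoined at 8 in one operation, steps 1 to 3 being dropped. No compound outside the list arises on this path (F0).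

2. Step 4. The iminium reagent may O-formylate or O-sulfonylate the free C5 hydroxyl or attack the electron-rich hydroquinone ring faster than the methylene, and the hydroquinone may be oxidised on heating. Fallback: the hydroxyl is masked before ring closure. Setting out from 8, BnBr and K2CO3 in acetone should alkylate only the non-chelated hydroxyl to give 1-[5-(benzyloxy)-2-hydroxy-4-methoxyphenyl]-2-(3,4,5-trimethoxyphenyl)ethanone F1. Heating F1 with N,N-dimethylformamide dimethyl acetal in toluene at 100 °C should close ring C through the enaminone to 6-(benzyloxy)-7-methoxy-3-(3,4,5-trimethoxyphenyl)-4H-chromen-4-one F2. Hydrogenolysis (H2, Pd/C, EtOAc–MeOH, stopped at uptake of one equivalent) then returns to the route at 11.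

3. Step 2. Alkylation may run on to the chelated hydroxyl or to the doubly activated benzylic carbon, giving over-methylated material that is hard to separate. Fallback: the methyl group arrives with the phenol. Setting out from acid 2, esterification with purchased 3-methoxyphenol (COc1cccc(O)c1; DCC, DMAP, CH2Cl2) gives 3-methoxyphenyl (3,4,5-trimethoxyphenyl)acetate F3. A Fries rearrangement of F3 in BF3·Et2O at 90 °C should move the acyl group to the carbon ortho to the oxygen and para to the methoxyl, where the ketone is held as a chelate, and rejoin the route at 5; steps 1 and 2 are dropped.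

**Further compounds**
F0 | step 3 | none | none
F1 | step 4 | 1-[5-(benzyloxy)-2-hydroxy-4-methoxyphenyl]-2-(3,4,5-trimethoxyphenyl)ethanone | COc1cc(O)c(C(=O)Cc2cc(OC)c(OC)c(OC)c2)cc1OCc1ccccc1
F2 | step 4 | 6-(benzyloxy)-7-methoxy-3-(3,4,5-trimethoxyphenyl)-4H-chromen-4-one | COc1cc2occ(-c3cc(OC)c(OC)c(OC)c3)c(=O)c2cc1OCc1ccccc1
F3 | step 2 | 3-methoxyphenyl (3,4,5-trimethoxyphenyl)acetate | COc1cccc(OC(=O)Cc2cc(OC)c(OC)c(OC)c2)c1
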